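73.7 h⁻¹ was the number I froze: the turnover rate, product made per hour per catalyst charged, read from Tuesday's run, where product climbed from 13.7 % at 1.33 h to 29.1 % at 2.50 h, each reading scattering by 0.5 percentage points.

| flask | starting material | coupling partner | free catalyst | remark | time |
|---|---|---|---|---|---|
| Tuesday's | 0.28 M (fed, over 2.5 h) | 0.263 M | 0.50 mM | run made earlier; the fed solution adds 0.20 times the starting volume |  |
| south | 0.25 M (fed, over 2.5 h) | 0.263 M | 0.50 mM | the fed solution adds 0.20 times the starting volume | 4.0 h |
| north-west | 0.25 M (fed, over 1.2 h) | 0.200 M | 1.5 mM | the fed solution adds 0.20 times the starting volume | 4.0 h |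
| south-west | 0.25 M (fed, over 2.5 h) | 0.263 M | 0.12 mM | the fed solution adds 0.20 times the starting volume | 4.0 h |
| east | 0.25 M (fed, over 10 h) | 0.263 M | 0.50 mM | the fed solution adds 0.20 times the starting volume | 4.0 h |
| west | 0.15 M (fed, over 2.5 h) | 0.263 M | 2.0 mM | the fed solution adds 0.20 times the starting volume | 4.0 h |

Tuesday's run (percent of the starting material charged)

| time / h | product / % |
|---|---|
| 0.417 | 1.8 |
| 0.833 | 6.6 |
| 1.33 | 13.7 |
| 1.50 | 15.1 |
| 2.00 | 21.8 |
| 2.50 | 29.1 |

(each reading ± 0.5 percentage points)

- amounts are per litre of the starting volume; all of the dose is in the solution fed
- percentages count the whole charge, also what has not yet gone in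
- no earlier run changes the charge of free catalyst; that part of a forecast is a guess

- all flasks from highest to lowest amount of product, in percent of the starting material charged, at 4.0 h (south / north-west / south-west / east / west)
- the amount of product, in percent of the starting material charged of the flask you put first, at 4.0 h
- the amount of product, in percent of the starting material charged of the flask you put last, at 4.0 h

I ran south-west, the flask with the lowest charge of free catalyst, in slow motion. In the first instants starting material was just arriving: on Tuesday 16.7 % of the charge had been fed at 0.417 h, and the average rate up to then was a third of the later one. In the middle, the feed of south-west delivered 100 mM h⁻¹. I took the catalyst to work in proportion to c(free catalyst), which no run tests, so in my reckoning it consumed 8.85 mM h⁻¹, and the feed ran ten times faster. So I let starting material pile up in south-west, its feed being faster than its consumption, and treated the rate as pseudo-zero-order in it. For the end of the feed at 2.5 h I reckoned product at 8.85 %, and I let the rate go on unchanged. By 4.0 h that made 14.2 %, having used 13.5 % of the coupling partner.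

The charge of the limiting reagent divided by this rate is a work time: 28.3 h for south-west, longer than any other flask's. West needed 1.02 h by this reckoning, less than the 1.50 h between the end of its feed and the reading, so I expected it finished.

The forecast, saying “I assume rate is proportional to catalyst”, gave west > north-west > south > east > south-west, with 90 % (75 % to 97 %) at the top and 16 % (10 % to 22 %) at the bottom, where my figure was 14.2 %.

The flasks gave west > north-west > south > east > south-west. West reached 99.7 %, above the forecast's range, and south-west 14.5 %.

    starting material + free catalyst ⇌ catalyst intermediate A (K = 13.0 M⁻¹, k = 11.0 M⁻¹ s⁻¹)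
    catalyst intermediate A ⇌ catalyst intermediate B (K = 2.80, k = 0.0660 s⁻¹)
    coupling partner + catalyst intermediate B ⇌ catalyst intermediate C (K = 1.90 M⁻¹, k = 1.40 M⁻¹ s⁻¹)
    catalyst intermediate C → free catalyst + product (k = 0.340 s⁻¹)

West had come to rest: 0.251 % of its starting material remained at 4.00 h, and at 40.0 h its product stood at 100 %. South-west had not: at 4.00 h, 85 % of its charged starting material and 86 % of its charged coupling partner were still there, unbound. The turnover rate gives 53.1 % at 15 h, and south-west left that long held 51.5 %. At 40.0 h the same rate gives 142 %, more than the charge. South-west held 89.8 % at 40.0 h, with 10.2 % of its starting material left.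

(Readings and results stem from a simulated flask from invented constants; scatter was added.)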